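# Proposed total synthesis of cyclointegrin by two-carbon ring enlargement of a chromanone enamine

## Analysis of the target

Cyclointegrin (C21H20O6) is a tetracyclic flavone. Ring A is the benzene ring of the chromone (5-OH chelated to C4=O, 7-OCH3), ring C is the 4-pyranone (O1, C2, C3, C4), and ring B is the 2-aryl group (4'-OH, 2'-O-alkyl). Ring D is an eight-membered oxocine made of O2'–C(CH3)2–CH2–CH2–C3=C2–C1'–C2'. The molecule has no stereocentre; the twisted C2–C1' axis inside ring D is conformationally mobile and poses no configurational problem.

The sensitive groups are:
- the tertiary alkyl aryl ether O2'–C(CH3)2, which strong protic or Lewis acids can ionise, opening ring D;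
- the 5-OH/7-OCH3 pair, which rules out late demethylation with boron or aluminium halides;
- the free 4'-phenol;
- the pyranone, which opens under strong base.

The difficulty lies in ring D. It is a medium ring that contains a tertiary C–O bond and the tetrasubstituted C2=C3 bond, so any end-to-end closure meets an unfavourable eight-membered transition state. In addition, a 3-alkylflavone normally requires a C-alkylation that competes with O-alkylation.

The feature the route exploits: read from ring B, the sequence C1'–C2'–O2'–C(CH3)2–CH2 plus C2 (which is at the ketone oxidation level) is a 2,2-dimethylchroman-4-one. Ring D is that chromanone with two carbons, C3 and the CH2 attached to it, inserted between the carbonyl carbon and the α-CH2. C3 also carries the C4 carbonyl bound to ring A, so the inserted two-carbon unit is an aryl ethynyl ketone.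

## Retrosynthetic reasoning

**From cyclointegrin 18 back to 16.** No skeletal bond is cut. The CH2–CH2 segment of ring D is traced back to a cis CH=CH unit and the 4'-OH to a benzyl ether. One catalytic hydrogenation, running through O-benzylcyclointegrin 17, then finishes the synthesis. The alkene is the footprint of the alkyne carbons that the key step inserts.

**From 16 back to 14.** The O1–C2 bond of ring C is cut. In the benzoxocine 14 the future C2 carries a pyrrolidin-1-yl group and the future C3 carries the ring A aroyl group, a vinylogous amide. Acid removes both methoxymethyl groups to give bisphenol 15. One ortho hydroxyl then adds to the amine-bearing carbon and expels the amine. Ring A of 15 is symmetric about its C1–C4 axis, so either hydroxyl gives the same chromone and the other becomes the chelated 5-OH. The forward step must do this without ionising the tertiary allylic ether.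

**From 14 back to enamine 6 and ynone 12 (key disconnection).** Two bonds of ring D are cut: C2–C3, and the bond between the two future CH2 carbons. The chromanone C3–C4 bond is restored. This cut was chosen because it turns the eight-membered ring into a six-membered ring plus a two-carbon unit. It moves the tertiary ether into a ring where it is trivial to make, and it places the aroyl group exactly 1,3 to the amine-bearing carbon, as ring C needs. In the forward direction, the enamine carbon of 6 must add to the alkyne terminus of 12, the cyclobutene 13 must form, and 13 must open to the ring-enlarged 14.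

**From 6 back to 5, 4, 1 and 2.** The enamine 6 comes from ketone 5 by condensation with a secondary amine, and 5 from phenol 4 by benzylation. Chromanone 4 is cut at the aryl–carbonyl bond and at O–C(CH3)2, giving resorcinol 1 and 3-methylbut-2-enoic acid 2. The forward reaction is a Friedel–Crafts acylation followed by oxa-Michael closure through aryl ketone 3. This makes the tertiary alkyl aryl ether of the target in the first step.

**From 12 back to 11, 10, 8 and 7.** Ynone 12 comes from the propargylic alcohol 11 by oxidation, and 11 from aldehyde 10 by addition of an ethynyl nucleophile. The formyl carbon of 10, the future C4, is attached through aryllithium 9 at the position between the two methoxymethoxy groups of 8. Compound 8 is the bis-protected form of 5-methoxyresorcinol 7. The symmetric 2,6-dioxygenation removes any regiochemical question in the closure of ring C.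

## Alternatives that were turned down

**Alternative 1:** the textbook, biomimetic disconnection of O2'–C(CH3)2. The forward key step is an acid-mediated Markovnikov addition of the 2'-OH to the olefin of the 3-prenylflavone A1, closing ring D end to end. It was turned down for three reasons:
- It is the route most chemists would draw first.
- A1 needs a tetra-oxygenated flavone with three differentiated phenols and a C3-prenylation that competes with O-alkylation, which amounts to about ten steps before the key step.
- The tertiary cation from A1 has several outlets: capture by the 2'-OH through an eight-membered transition state across a twisted aryl–pyranone bond, capture by the C4 carbonyl oxygen through a six-membered one, loss of a proton, or capture by water. The same acid that closes ring D can reopen it, and nothing in A1 biases the cation towards the medium ring.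

**Alternative 2:** disconnection of C2–C1'. The forward key step is an intramolecular palladium-catalysed C2–H arylation of the 3-alkylchromone A2 by its aryl bromide. It was turned down for these reasons:
- The tertiary alkyl aryl ether of A2 would have to be made intermolecularly from a hindered ortho-bromophenol and a tertiary carbon, where elimination dominates.
- The closure needs a nine-membered palladacycle, with an aryl–palladium bond flanked by the bulky alkoxy group, attacking the less reactive C2–H of a chromone. Protodebromination and intermolecular coupling are the likely outcomes.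
- A2 would cost at least eight steps.

**Alternative 3:** disconnection of ring C on a preformed eight-membered ketone. The forward key step is C-acylation of the enolate of benzoxocinone A3 with a ring A aroyl electrophile, followed by cyclodehydration (Baker–Venkataraman logic on a cyclic ketone). It was turned down for these reasons:
- A3 already contains the whole difficulty. It is only reachable by an end-to-end medium-ring closure, or by two successive one-carbon homologations of 5 with poor migratory selectivity between aryl and alkyl.
- Acylation of a hindered medium-ring enolate with a 2,6-disubstituted aroyl electrophile favours oxygen over carbon.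
- The chosen key step delivers the same oxidation pattern directly from 5 via its enamine, with the aroyl group already in place.

Key step: step 8

Remark on the chemistry: the target is achiral. Carbinol 11 and cyclobutene 13 are racemic, and the ring double bonds of 14 to 16 are cis; none of these elements survives to the target. Flavone numbering (C2, C3, C4, 2', 4') is used for the late compounds.

## Route

Step 1
Reactants: 1 resorcinol; 2 3-methylbut-2-enoic acid
Product: 4 7-hydroxy-2,2-dimethylchroman-4-one, via aryl ketone 3 (not isolated)
Conditions: P2O5/MeSO3H (1:10 w/w), 70 °C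
Reagents that add atoms: none
Why: Friedel–Crafts acylation para to one hydroxyl gives the 2,4-dihydroxyphenyl enone 3, whose ortho hydroxyl closes the pyranone by 6-endo oxa-Michael addition to the β,β-dimethyl enone; the tertiary alkyl aryl ether of the target is thus made in an easy six-membered closure.

Step 2
Reactants: 4 7-hydroxy-2,2-dimethylchroman-4-one
Product: 5 7-(benzyloxy)-2,2-dimethylchroman-4-one
Conditions: BnBr, K2CO3, acetone, reflux
Reagents that add atoms: benzyl bromide, BrCc1ccccc1
Why: Williamson etherification of the only phenol; the benzyl ether tolerates TiCl4/amine, the thermal key step and aqueous acid, and is removed in the final hydrogenation at no extra step.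

Step 3
Reactants: 5 7-(benzyloxy)-2,2-dimethylchroman-4-one
Product: 6 1-[7-(benzyloxy)-2,2-dimethyl-2H-chromen-4-yl]pyrrolidine
Conditions: pyrrolidine (6 equiv), TiCl4 (0.6 equiv), toluene, 0 °C to rt; filtration under argon, used crude
Reagents that add atoms: pyrrolidine, C1CCNC1
Why: TiCl4-mediated enamine condensation, the standard method for conjugated and hindered aryl ketones; TiCl4 acts as Lewis acid and water scavenger, and the only enolisable position (C3) fixes the double bond.

Step 4
Reactants: 7 5-methoxybenzene-1,3-diol
Product: 8 1-methoxy-3,5-bis(methoxymethoxy)benzene
Conditions: MOMCl, i-Pr2NEt, CH2Cl2, 0 °C to rt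
Reagents that add atoms: chloromethyl methyl ether, COCCl
Why: Double O-alkylation to the bis-acetal; the methoxymethyl groups direct the metalation of step 5 and are cleaved by the mild acid of step 9.

Step 5
Reactants: 8 1-methoxy-3,5-bis(methoxymethoxy)benzene
Product: 10 4-methoxy-2,6-bis(methoxymethoxy)benzaldehyde, via aryllithium 9 (not isolated)
Conditions: n-BuLi, TMEDA, THF, 0 °C; DMF, 0 °C to rt; aq NH4Cl
Reagents that add atoms: N,N-dimethylformamide, CN(C)C=O
Why: Directed ortho-metalation; the position flanked by two chelating methoxymethoxy groups should be deprotonated in preference to those next to the weaker methoxy director, and formylation of 9 installs the future C4.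

Step 6
Reactants: 10 4-methoxy-2,6-bis(methoxymethoxy)benzaldehyde
Product: 11 1-[4-methoxy-2,6-bis(methoxymethoxy)phenyl]prop-2-yn-1-ol (racemic)
Conditions: HC≡CMgBr, THF, 0 °C; aq NH4Cl
Reagents that add atoms: ethynylmagnesium bromide, C#C[Mg]Br
Why: Grignard 1,2-addition to a non-enolisable aldehyde; the new stereocentre is formed as a racemate and is removed by the next oxidation.

Step 7
Reactants: 11 1-[4-methoxy-2,6-bis(methoxymethoxy)phenyl]prop-2-yn-1-ol
Product: 12 1-[4-methoxy-2,6-bis(methoxymethoxy)phenyl]prop-2-yn-1-one
Conditions: MnO2, CH2Cl2, rt
Reagents that add atoms: none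
Why: Oxidation of a benzylic, propargylic alcohol with activated MnO2 under neutral conditions, which leaves the acetals and the terminal alkyne untouched; the ynone is used without storage.

Step 8
Reactants: 6 1-[7-(benzyloxy)-2,2-dimethyl-2H-chromen-4-yl]pyrrolidine; 12 1-[4-methoxy-2,6-bis(methoxymethoxy)phenyl]prop-2-yn-1-one
Product: 14 [9-(benzyloxy)-2,2-dimethyl-6-(pyrrolidin-1-yl)-2H-1-benzoxocin-5-yl][4-methoxy-2,6-bis(methoxymethoxy)phenyl]methanone, via aminocyclobutene 13 (not isolated)
Conditions: toluene, 0 °C to rt, then 90 °C
Reagents that add atoms: none
Why: The nucleophilic C3 of enamine 6 adds to the unsubstituted terminus of ynone 12, and the iminium/allenolate zwitterion collapses by a 4-exo closure onto the iminium carbon to give the cis-fused aminocyclobutene 13, a stepwise thermal [2+2] cycloaddition. On heating, the strained cyclobutene opens by cleavage of the σ bond that was the chromanone C3–C4 bond, a 4π ring opening assisted by the donor nitrogen and the acceptor ketone. This inserts both alkyne carbons into the six-membered ring, so ring D is closed by ring enlargement from six to eight members and not by an end-to-end closure. The closest known reaction type is the two-carbon ring enlargement of cyclic ketone enamines with acetylenic esters and acetylenic ketones through aminocyclobutenes, which is also practised on enamines of benzo-fused ketones. No stereocentre remains: the two stereocentres of racemic 13 are destroyed in the opening, and both ring double bonds of 14 are cis because the stepwise opening can relax to the unstrained diene of the eight-membered ring. Regiochemistry is fixed by polarity (enamine β-carbon to ynone β-carbon), which puts the aroyl group on the carbon next to the amine-bearing carbon, the 1,3-relationship of C4 and C2 of the flavone. The step needs ring closure of the zwitterion to outrun proton transfer, which would give an open-chain dienaminone; the aprotic non-polar solvent, an amine-free enamine and the aryl-stabilised iminium favour closure. The two ortho substituents of the aroyl group shield its carbonyl against 1,2-attack.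

Step 9
Reactants: 14 [9-(benzyloxy)-2,2-dimethyl-6-(pyrrolidin-1-yl)-2H-1-benzoxocin-5-yl][4-methoxy-2,6-bis(methoxymethoxy)phenyl]methanone
Product: 16 4'-O-benzyl-didehydrocyclointegrin (5-hydroxy-7-methoxy-4'-benzyloxyflavone bridged C3–CH=CH–C(CH3)2–O2' with a cis double bond), via bisphenol 15 (not isolated)
Conditions: 3 M aq HCl, MeOH/THF, 45 °C
Reagents that add atoms: none
Why: Acetal solvolysis frees the two equivalent ortho phenols, and one of them adds to the protonated vinylogous amide and expels pyrrolidine (enaminone-to-chromone cyclisation, 6-membered closure of ring C); hydrolysis of the enaminone to the β-diketone followed by cyclodehydration leads to the same chromone, and the remaining phenol is the chelated 5-OH.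

Step 10
Reactants: 16 4'-O-benzyl-didehydrocyclointegrin
Product: 18 cyclointegrin, via O-benzylcyclointegrin 17 (not isolated)
Conditions: H2 (1 atm), Pd/C, EtOAc/MeOH, rt
Reagents that add atoms: none
Why: Heterogeneous hydrogenation saturates the cis-disubstituted ring alkene and hydrogenolyses the benzyl ether in one operation; the tetrasubstituted C2=C3 bond of the pyranone should survive these mild conditions, as 2,2-dimethylchromenes fused to flavones normally do.

## Compound list

1 | resorcinol | Oc1cccc(O)c1 | starting material
2 | 3-methylbut-2-enoic acid | CC(C)=CC(=O)O | starting material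
3 | 1-(2,4-dihydroxyphenyl)-3-methylbut-2-en-1-one | CC(C)=CC(=O)c1ccc(O)cc1O | intermediate (not isolated)
4 | 7-hydroxy-2,2-dimethylchroman-4-one | CC1(C)CC(=O)c2ccc(O)cc2O1 | intermediate
5 | 7-(benzyloxy)-2,2-dimethylchroman-4-one | CC1(C)CC(=O)c2ccc(OCc3ccccc3)cc2O1 | intermediate
6 | 1-[7-(benzyloxy)-2,2-dimethyl-2H-chromen-4-yl]pyrrolidine | CC1(C)C=C(N2CCCC2)c2ccc(OCc3ccccc3)cc2O1 | intermediate
7 | 5-methoxybenzene-1,3-diol (5-methoxyresorcinol) | COc1cc(O)cc(O)c1 | starting material
8 | 1-methoxy-3,5-bis(methoxymethoxy)benzene | COCOc1cc(OC)cc(OCOC)c1 | intermediate
9 | [4-methoxy-2,6-bis(methoxymethoxy)phenyl]lithium | [Li]c1c(OCOC)cc(OC)cc1OCOC | intermediate (not isolated)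
10 | 4-methoxy-2,6-bis(methoxymethoxy)benzaldehyde | COCOc1cc(OC)cc(OCOC)c1C=O | intermediate
11 | 1-[4-methoxy-2,6-bis(methoxymethoxy)phenyl]prop-2-yn-1-ol, racemic | C#CC(O)c1c(OCOC)cc(OC)cc1OCOC | intermediate
12 | 1-[4-methoxy-2,6-bis(methoxymethoxy)phenyl]prop-2-yn-1-one | C#CC(=O)c1c(OCOC)cc(OC)cc1OCOC | intermediate
13 | [6-(benzyloxy)-3,3-dimethyl-8b-(pyrrolidin-1-yl)-2a,8b-dihydro-3H-cyclobuta[c]chromen-1-yl][4-methoxy-2,6-bis(methoxymethoxy)phenyl]methanone, cis-fused, racemic (one enantiomer drawn) | CC1(C)Oc2cc(OCc3ccccc3)ccc2[C@]2(N3CCCC3)C(C(=O)c3c(OCOC)cc(OC)cc3OCOC)=C[C@H]12 | intermediate (not isolated)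
14 | [9-(benzyloxy)-2,2-dimethyl-6-(pyrrolidin-1-yl)-2H-1-benzoxocin-5-yl][4-methoxy-2,6-bis(methoxymethoxy)phenyl]methanone, both ring double bonds cis | CC1(C)/C=C\C(C(=O)c2c(OCOC)cc(OC)cc2OCOC)=C(\N2CCCC2)c2ccc(OCc3ccccc3)cc2O1 | intermediate
15 | [9-(benzyloxy)-2,2-dimethyl-6-(pyrrolidin-1-yl)-2H-1-benzoxocin-5-yl](2,6-dihydroxy-4-methoxyphenyl)methanone | CC1(C)/C=C\C(C(=O)c2c(O)cc(OC)cc2O)=C(\N2CCCC2)c2ccc(OCc3ccccc3)cc2O1 | intermediate (not isolated)
16 | 4'-O-benzyl-didehydrocyclointegrin: 5-hydroxy-7-methoxyflavone with 4'-OBn, whose C3 and O2' are bridged by cis-CH=CH–C(CH3)2 (C3–CH=CH–C(CH3)2–O2') | CC1(C)/C=C\c2c(oc3cc(OC)cc(O)c3c2=O)-c2ccc(OCc3ccccc3)cc2O1 | intermediate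
17 | O-benzylcyclointegrin: cyclointegrin carrying a benzyl ether at the 4'-oxygen | CC1(C)CCc2c(oc3cc(OC)cc(O)c3c2=O)-c2ccc(OCc3ccccc3)cc2O1 | intermediate (not isolated)
18 | cyclointegrin | COc1cc(O)c2c(=O)c3c(oc2c1)-c1ccc(O)cc1OC(C)(C)CC3 | target

## Step count and risk

Total step count: 10 (steps 1 to 3 for the ring B branch, steps 4 to 7 for the ring A branch, steps 8 to 10 after the union).
Longest linear sequence: 7 steps (steps 4, 5, 6, 7, 8, 9, 10, from 7 to 18).

**Step 8 (key step).** Three things are most likely to go wrong:
- proton transfer within the zwitterion before the four-membered ring closes, which diverts the material to an open-chain conjugate adduct;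
- slow attack of the enamine carbon, which sits next to the C(CH3)2 group;
- hydrolysis of the moisture-sensitive enamine before it reacts.

The fallback sets out from 5 and comes back at 16; it also bypasses step 3. Ketone 5 is silylated (TBSOTf, Et3N, CH2Cl2) to the silyl enol ether tert-butyl{[7-(benzyloxy)-2,2-dimethyl-2H-chromen-4-yl]oxy}dimethylsilane F1. F1 is combined with ynone 12 under acid catalysis (Tf2NH, CH2Cl2, −78 °C). This is a Mukaiyama–Michael addition followed by closure, the known acid-catalysed [2+2] reaction of silyl enol ethers with acetylenic carbonyl compounds, and gives the silyloxycyclobutene F2. The acid activates the ynone, and there is no acidic ammonium proton to quench the intermediate. Treatment of F2 with Bu4NF frees the alkoxide, whose accelerated ring opening gives the ring-enlarged cyclic β-diketone F3. The conditions of step 9 then remove the acetals and cyclodehydrate F3 to 16.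

**Step 9.** The risk is ionisation of the tertiary allylic aryl ether in acid, with loss of a proton and opening of ring D, before or after ring C has closed. The reaction may also stall at the β-diketone stage. The fallback sets out from 14 and comes back at 18 by inverting the order of the endgame, so that no allylic ether meets acid. Hydrogenation of 14 (H2, Pd/C, EtOAc) should saturate the disubstituted ring alkene and remove the benzyl group, leaving the tetrasubstituted vinylogous amide. This gives the saturated enaminone [9-hydroxy-2,2-dimethyl-6-(pyrrolidin-1-yl)-3,4-dihydro-2H-1-benzoxocin-5-yl][4-methoxy-2,6-bis(methoxymethoxy)phenyl]methanone F4. Aqueous HCl in MeOH then cleaves the acetals and closes ring C to give 18 directly.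

**Step 10.** The risk is hydrogenolysis of the allylic C–O bond through an allylpalladium species before the alkene is saturated, which would open ring D. Slow over-reduction of the pyranone is a second risk. The fallback sets out from 16 and comes back at 18. It separates the two tasks and removes the metal from the alkene reduction. Diimide, generated from 2-nitrobenzenesulfonylhydrazide and Et3N, saturates the cis alkene by concerted hydrogen transfer to give 17. The benzyl ether of 17, which no longer has an allylic C–O bond, is then hydrogenolysed over Pd/C. No new compound arises.

**Step 3.** The risk is retro-oxa-Michael opening of the chromanone by the amine and the Lewis acid, or incomplete condensation of the conjugated, peri-hindered aryl ketone. The fallback sets out from 5 and comes back at 6. It replaces the condensation with a cross-coupling. Enolisation and triflation (KN(SiMe3)2, PhNTf2, THF, −78 °C) give the vinyl triflate 7-(benzyloxy)-2,2-dimethyl-2H-chromen-4-yl trifluoromethanesulfonate F5. Amination of F5 with pyrrolidine under a zerovalent palladium catalyst (Pd2(dba)3, BINAP, Cs2CO3, toluene, 80 °C) gives enamine 6.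

## Further compounds

F1 | step 8 | tert-butyl{[7-(benzyloxy)-2,2-dimethyl-2H-chromen-4-yl]oxy}dimethylsilane | CC1(C)C=C(O[Si](C)(C)C(C)(C)C)c2ccc(OCc3ccccc3)cc2O1
F2 | step 8 | [6-(benzyloxy)-8b-{[tert-butyl(dimethyl)silyl]oxy}-3,3-dimethyl-2a,8b-dihydro-3H-cyclobuta[c]chromen-1-yl][4-methoxy-2,6-bis(methoxymethoxy)phenyl]methanone, cis-fused, racemic | CC1(C)Oc2cc(OCc3ccccc3)ccc2[C@]2(O[Si](C)(C)C(C)(C)C)C(C(=O)c3c(OCOC)cc(OC)cc3OCOC)=C[C@H]12
F3 | step 8 | 9-(benzyloxy)-5-[4-methoxy-2,6-bis(methoxymethoxy)benzoyl]-2,2-dimethyl-2H-1-benzoxocin-6(5H)-one, racemic, cis ring alkene | CC1(C)/C=C\C(C(=O)c2c(OCOC)cc(OC)cc2OCOC)C(=O)c2ccc(OCc3ccccc3)cc2O1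
F4 | step 9 | [9-hydroxy-2,2-dimethyl-6-(pyrrolidin-1-yl)-3,4-dihydro-2H-1-benzoxocin-5-yl][4-methoxy-2,6-bis(methoxymethoxy)phenyl]methanone | CC1(C)CC/C(C(=O)c2c(OCOC)cc(OC)cc2OCOC)=C(/N2CCCC2)c2ccc(O)cc2O1
F0 | step 10 | none | none
F5 | step 3 | 7-(benzyloxy)-2,2-dimethyl-2H-chromen-4-yl trifluoromethanesulfonate | CC1(C)C=C(OS(=O)(=O)C(F)(F)F)c2ccc(OCc3ccccc3)cc2O1
A1 | alternative 1 | 2-(2,4-dihydroxyphenyl)-5-hydroxy-7-methoxy-3-(3-methylbut-2-en-1-yl)-4H-chromen-4-one | COc1cc(O)c2c(=O)c(CC=C(C)C)c(-c3ccc(O)cc3O)oc2c1
A2 | alternative 2 | 3-{3-[5-(benzyloxy)-2-bromophenoxy]-3-methylbutyl}-5-hydroxy-7-methoxy-4H-chromen-4-one | COc1cc(O)c2c(=O)c(CCC(C)(C)Oc3cc(OCc4ccccc4)ccc3Br)coc2c1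
A3 | alternative 3 | 9-(benzyloxy)-2,2-dimethyl-3,4-dihydro-2H-1-benzoxocin-6(5H)-one | CC1(C)CCCC(=O)c2ccc(OCc3ccccc3)cc2O1
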